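**Late flask.** Late in this flask I expected the target to have stopped rising, and what I wanted to know was the level at which it would stand by then.

starting material 1.5 M; reagent 0.750 M (in portions, 4); precatalyst 7.5 mM; time 30 min; the portions of reagent follow each other after 10 s, the first at the start

    reagent + free catalyst → catalyst intermediate A (k1 = 33 M⁻¹ s⁻¹)
    catalyst intermediate A → by-product + catalyst intermediate B (k2 = 20 s⁻¹)
    starting material + catalyst intermediate B ⇌ catalyst intermediate C (K3 = 21 M⁻¹, k3 = 5.0 M⁻¹ s⁻¹)
    catalyst intermediate C ⇌ catalyst intermediate D (K4 = 0.11, k4 = 5.3 s⁻¹)
    catalyst intermediate D → free catalyst + target (k5 = 6.4 s⁻¹)
    precatalyst → free catalyst (k6 = 0.0016 s⁻¹)
    reagent + free catalyst + target → free catalyst + over-reaction product (k7 = 0.30 M⁻² s⁻¹)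

- why nothing more happens at 30 min, or that something still does (the reagent has run out first / forward and back rates have come level / all of the starting material has reacted / no working catalyst is left / it is still moving)
- share of the starting material used up at 30 min
- target at 30 min, in percent of the starting material charged
- amount of target if the flask were left three thousand times as long, in percent of the starting material charged

- the reaction counts as stopped when no species that holds the starting material changes by six tenths of a point or more over the second half of the time
- run time (flask): 30 min

**Two amounts.** I followed one round of the catalyst: step 1 took one reagent, step 3 took one starting material, and step 5 gave one target and handed back free catalyst. The catalyst therefore dropped out of the count, which left [reagent] charged, 0.750 M, against [starting material] charged, 1.5 M. I took equal charges, the symmetric case where in this count both end together, as the zero of the scale, and I carried the charge ratio, [reagent] charged over [starting material] charged, 50.0%. Because the reagent was the smaller charge, it was the limiting reagent, so I committed to conversion, target at the asked time and target after the long wait all at that ratio, with the reagent ending first.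

**Time test.** I still had to reckon how long the reagent charge would take. Catalyst intermediate C passes through catalyst intermediate D to target at about 0.621 s⁻¹, so the full catalyst charge, held as catalyst intermediate C, needs about 2.68 min for the whole reagent charge. As a rough allowance I took one half-life of precatalyst, 7.2 min, and after it 2 times that need, since by my reckoning half of the catalyst was out by then, which came to 12.6 min, shorter than the 30 min given.

**Forecast, result.** The forecast said the reagent has run out first, with 49.8% conversion, 49.7% target and 49.7% after the long wait, adding “Without reagent nothing further happens”. The simulation gave the reagent has run out first, with 49.8% conversion, 49.7% target and 49.7% after the long wait, which lies 0.30 percentage points under my ratio, while the flask held 0.168% of over-reaction product at 30.0 min and less reagent than starting material of their charges, 0% against 50%.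

**Neighbouring flask.** The neighbouring flask kept the reagent at 0.750 M but took 0.90 M of starting material, so the same ratio read 83.3%, with the reagent still the smaller charge. That flask gave 83.1% conversion and 82.8% target at 30.0 min, with reagent at 0% of its charge and starting material at 16.9%.

The numbers are made up; the rest is arithmetic.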